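## Retrosynthetic overview

1. The target is numbered on its lactone ring (6,7-dihydro-5H-oxepin-2-one: O1, C2(=O), C3=C4, C5, C6, C7; side-chain carbinol C1′). Desilylation and Baeyer–Villiger insertion of O1 between C2 and C7 lead back to cyclohex-2-en-1-one 19, so the seven-membered lactone is the only ring formed in the route and is made last, by ring expansion.
2. Key disconnection C7–C1′: an enantioselective anti-type boron aldol addition of the cross-conjugated enolate of enone 11 to aldehyde 16. This one step unites all 20 skeletal carbons and sets both stereocentres.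
3. Enabling feature: the ester unit O1–C2(=O) sits on the quaternary C7, and the other neighbour of C2 is the sp2 carbon C3 of the ring C3=C4 bond. With O1 removed, C7 is the only enolisable α-carbon of a cyclohexenone, so the tertiary C7–O / secondary C1′–OH pair is a latent β-hydroxy ketone.
4. Enone 11 comes from Birch reductive alkylation (dearomatisation) of 2-methoxy-3-methylbenzoic acid with the (Z)-homoallylic iodide 7 (from propargyl alcohol). The six arene carbons become C2–C7 of the lactone; the carbocycle is unveiled, not built.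
5. Aldehyde 16 comes from nerol (source of the 4′Z olefin) by silylation and cleavage of the distal olefin.

Key step: step 9

The enantiomer of the diazaborolidine controller is chosen to direct enolborinate 18 to the Si face of aldehyde 16, the relative configuration being fixed by the chair transition state in either series.

## Route

Step 1
Reactants: 1 prop-2-yn-1-ol
Product: 3 (2Z)-3-iodo-2-methylprop-2-en-1-ol, via chelated alkenylmagnesium alkoxide 2 (not isolated)
Conditions: MeMgBr (2.5 equiv), CuI (cat.), THF, −10 °C → rt; then I2, −10 °C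
Reagents that add atoms: methylmagnesium bromide, C[Mg]Br; iodine, II
Why: Copper-catalysed anti-carbomagnesiation of the propargylic alkoxide puts methyl on C2 and magnesium on C3 cis to the CH2O group (five-membered chelate), and iodinolysis with retention gives the (Z)-iodide that fixes the geometry of the left-hand olefin.

Step 2
Reactants: 3 (2Z)-3-iodo-2-methylprop-2-en-1-ol
Product: 4 tert-butyl{[(2Z)-3-iodo-2-methylprop-2-en-1-yl]oxy}diphenylsilane
Conditions: TBDPSCl, imidazole, CH2Cl2, 0 °C → rt
Reagents that add atoms: tert-butyl(chloro)diphenylsilane, CC(C)(C)[Si](Cl)(c1ccccc1)c1ccccc1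
Why: Standard silylation of a primary alcohol; the TBDPS ether is chosen because it survives the aqueous acid of step 5 and the periodic acid of step 8.

Step 3
Reactants: 4 tert-butyl{[(2Z)-3-iodo-2-methylprop-2-en-1-yl]oxy}diphenylsilane
Product: 6 (3Z)-5-[(tert-butyldiphenylsilyl)oxy]-4-methylpent-3-en-1-ol, via alkenyllithium 5 (not isolated)
Conditions: t-BuLi (2 equiv), Et2O, −78 °C; then oxirane, BF3·OEt2, −78 °C
Reagents that add atoms: oxirane, C1CO1
Why: Iodine–lithium exchange proceeds with retention of olefin geometry, and BF3-assisted opening of oxirane by the alkenyllithium at −78 °C (cold enough to suppress 1,4-silyl migration) adds the two-carbon arm.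

Step 4
Reactants: 6 (3Z)-5-[(tert-butyldiphenylsilyl)oxy]-4-methylpent-3-en-1-ol
Product: 7 tert-butyl{[(2Z)-5-iodo-2-methylpent-2-en-1-yl]oxy}diphenylsilane
Conditions: I2, PPh3, imidazole, CH2Cl2, 0 °C
Reagents that add atoms: iodine, II
Why: Appel-type iodination of an unhindered primary alcohol, neutral enough for the allylic silyl ether.

Step 5
Reactants: 7 tert-butyl{[(2Z)-5-iodo-2-methylpent-2-en-1-yl]oxy}diphenylsilane; 8 2-methoxy-3-methylbenzoic acid
Product: 11 2-{(3Z)-5-[(tert-butyldiphenylsilyl)oxy]-4-methylpent-3-en-1-yl}-6-methylcyclohex-2-en-1-one (racemic at C6), via dilithium dienolate 9 (not isolated), via alkylated dihydrobenzoic acid 10 (not isolated)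
Conditions: 8, Li, NH3(l)/THF, −78 °C; piperylene; then 7, −78 → −33 °C; NH4Cl; then 1 M HCl, THF, 45 °C
Reagents that add atoms: water, O
Why: Birch reductive alkylation: the benzoate is reduced to the 1,4-dihydro dianion, which is alkylated at C1 by the primary iodide; hydrolysis of the enol ether, decarboxylation of the β-keto acid and conjugation of the olefin then give the 2-alkyl-6-methylcyclohex-2-enone.

Step 6
Reactants: 12 nerol [(2Z)-3,7-dimethylocta-2,6-dien-1-ol]
Product: 13 tert-butyl{[(2Z)-3,7-dimethylocta-2,6-dien-1-yl]oxy}diphenylsilane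
Conditions: TBDPSCl, imidazole, CH2Cl2, 0 °C → rt
Reagents that add atoms: tert-butyl(chloro)diphenylsilane, CC(C)(C)[Si](Cl)(c1ccccc1)c1ccccc1
Why: Standard silylation; the 2Z olefin of nerol is carried unchanged into the target.

Step 7
Reactants: 13 tert-butyl{[(2Z)-3,7-dimethylocta-2,6-dien-1-yl]oxy}diphenylsilane
Product: 15 tert-butyl{[(2Z)-5-(3,3-dimethyloxiran-2-yl)-3-methylpent-2-en-1-yl]oxy}diphenylsilane (racemic epoxide), via bromohydrin 14 (not isolated)
Conditions: NBS, THF/H2O, 0 °C; then K2CO3, MeOH, rt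
Reagents that add atoms: water, O
Why: Bromohydrin formation is selective for the distal, more electron-rich olefin (the 2,3-olefin is deactivated by the allylic oxygen and shielded by the silyl group), and base closes the epoxide.

Step 8
Reactants: 15 tert-butyl{[(2Z)-5-(3,3-dimethyloxiran-2-yl)-3-methylpent-2-en-1-yl]oxy}diphenylsilane
Product: 16 (4Z)-6-[(tert-butyldiphenylsilyl)oxy]-4-methylhex-4-enal
Conditions: H5IO6, THF/Et2O, 0 °C
Reagents that add atoms: none
Why: Periodic acid opens the epoxide to the glycol and cleaves it in one operation, releasing acetone and the aldehyde without touching the remaining trisubstituted olefin.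

Step 9
Reactants: 11 2-{(3Z)-5-[(tert-butyldiphenylsilyl)oxy]-4-methylpent-3-en-1-yl}-6-methylcyclohex-2-en-1-one; 16 (4Z)-6-[(tert-butyldiphenylsilyl)oxy]-4-methylhex-4-enal
Product: 19 (6R)-6-{(1R,4Z)-6-[(tert-butyldiphenylsilyl)oxy]-1-hydroxy-4-methylhex-4-en-1-yl}-2-{(3Z)-5-[(tert-butyldiphenylsilyl)oxy]-4-methylpent-3-en-1-yl}-6-methylcyclohex-2-en-1-one, via lithium dienolate 17 (not isolated), via boron dienolate 18 (not isolated)
Conditions: LDA, THF, −78 °C; trans-2-bromo-4,5-diphenyl-1,3-ditosyl-1,3,2-diazaborolidine [enantiomer giving 19, from the commercial bis-sulfonamide and BBr3, CH2Cl2], −78 °C; then 16, −78 °C; pH 7 buffer, MeOH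
Reagents that add atoms: none
Why: Kinetic α′-deprotonation gives the cross-conjugated lithium dienolate 17 (C6–H is the only enolisable α-hydrogen, the other α-carbon being the sp2 C2), which is transmetallated to the enolborinate 18 and adds to aldehyde 16 through a closed six-membered chair transition state; the closest known reaction type is the enantioselective boron-mediated aldol addition of ketone and ester enolates under this C2-symmetric bis-sulfonamide controller. No ring is closed. The ring fixes the enolate geometry (methyl cis and ring CH2 trans to O–B), so with the aldehyde chain equatorial the new hydroxyl is set syn to the methyl group and anti to the ring CH2, which is the relative configuration the target needs once O1 is inserted with retention. The absolute sense (Si face of the aldehyde, giving 1′R and with it 6R) is imposed by the sulfonyl groups of the controller. The step needs site selectivity (α′ over γ deprotonation, secured by kinetic LDA conditions), chemoselectivity (1,2-addition to the aldehyde rather than to the enone, secured by the boron enolate at −78 °C) and suppression of retro-aldol cleavage of the quaternary aldolate (tight B–O chelate, cold buffered work-up).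

Step 10
Reactants: 19 aldol adduct
Product: 20 (6R)-2-{(3Z)-5-[(tert-butyldiphenylsilyl)oxy]-4-methylpent-3-en-1-yl}-6-{(1R,4Z)-6-[(tert-butyldiphenylsilyl)oxy]-4-methyl-1-[(triethylsilyl)oxy]hex-4-en-1-yl}-6-methylcyclohex-2-en-1-one
Conditions: TESOTf, 2,6-lutidine, CH2Cl2, −78 °C
Reagents that add atoms: triethylsilyl trifluoromethanesulfonate, CC[Si](CC)(CC)OS(=O)(=O)C(F)(F)F
Why: Silyl triflate with a hindered base silylates the neopentyl-type carbinol at low temperature without retro-aldol cleavage and blocks that pathway in the next step.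

Step 11
Reactants: 20 TES-protected aldol adduct
Product: 21 (7R)-3-{(3Z)-5-[(tert-butyldiphenylsilyl)oxy]-4-methylpent-3-en-1-yl}-7-{(1R,4Z)-6-[(tert-butyldiphenylsilyl)oxy]-4-methyl-1-[(triethylsilyl)oxy]hex-4-en-1-yl}-7-methyl-6,7-dihydrooxepin-2(5H)-one
Conditions: (Me3SiO)2, SnCl4 (cat.), (±)-trans-cyclohexane-1,2-diamine (cat.), 4 Å MS, CH2Cl2, 0 °C → rt
Reagents that add atoms: bis(trimethylsilyl) peroxide, C[Si](C)(C)OO[Si](C)(C)C
Why: Baeyer–Villiger oxidation: the tin-activated ketone adds the silyl peroxide and the peroxy hemiketal rearranges with migration of the tertiary C6 with retention (tertiary alkyl is favoured over the 1-alkylvinyl carbon, as in peracid oxidations of 6,6-disubstituted cyclohex-2-enones), so 6R becomes 7R, while the silyl peroxide, which has no electrophilic peracid oxygen, leaves the two trisubstituted olefins alone.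

Step 12
Reactants: 21 tris-silylated lactone
Product: 22 (7R)-7-[(1R,4Z)-1,6-dihydroxy-4-methylhex-4-en-1-yl]-3-[(3Z)-5-hydroxy-4-methylpent-3-en-1-yl]-7-methyl-6,7-dihydrooxepin-2(5H)-one (target)
Conditions: TBAF, AcOH, THF, 0 °C → rt
Reagents that add atoms: none
Why: Acetic-acid-buffered fluoride cleaves the two primary TBDPS ethers and the secondary TES ether while keeping the medium too weakly basic for lactone opening or acyl migration.

## Compound list

1 | prop-2-yn-1-ol | C#CCO | starting material
2 | chelated alkenylmagnesium alkoxide (4-methyl-2,5-dihydro-1,2-oxamagnesole) | CC1=C[Mg]OC1 | intermediate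
3 | (2Z)-3-iodo-2-methylprop-2-en-1-ol | C/C(=C/I)CO | intermediate
4 | tert-butyl{[(2Z)-3-iodo-2-methylprop-2-en-1-yl]oxy}diphenylsilane | C/C(=C/I)CO[Si](c1ccccc1)(c1ccccc1)C(C)(C)C | intermediate
5 | {(1Z)-3-[(tert-butyldiphenylsilyl)oxy]-2-methylprop-1-en-1-yl}lithium | C/C(=C/[Li])CO[Si](c1ccccc1)(c1ccccc1)C(C)(C)C | intermediate
6 | (3Z)-5-[(tert-butyldiphenylsilyl)oxy]-4-methylpent-3-en-1-ol | C/C(=C/CCO)CO[Si](c1ccccc1)(c1ccccc1)C(C)(C)C | intermediate
7 | tert-butyl{[(2Z)-5-iodo-2-methylpent-2-en-1-yl]oxy}diphenylsilane | C/C(=C/CCI)CO[Si](c1ccccc1)(c1ccccc1)C(C)(C)C | intermediate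
8 | 2-methoxy-3-methylbenzoic acid | COc1c(C)cccc1C(=O)O | starting material
9 | dilithium 2-methoxy-3-methylcyclohexa-2,5-dien-1-ide-1-carboxylate | COC1=C(C)CC=C[C-]1C(=O)[O-].[Li+].[Li+] | intermediate
10 | 1-{(3Z)-5-[(tert-butyldiphenylsilyl)oxy]-4-methylpent-3-en-1-yl}-2-methoxy-3-methylcyclohexa-2,5-diene-1-carboxylic acid (racemic) | COC1=C(C)CC=CC1(CC/C=C(/C)CO[Si](c2ccccc2)(c2ccccc2)C(C)(C)C)C(=O)O | intermediate
11 | 2-{(3Z)-5-[(tert-butyldiphenylsilyl)oxy]-4-methylpent-3-en-1-yl}-6-methylcyclohex-2-en-1-one (racemic at C6) | C/C(=C/CCC1=CCCC(C)C1=O)CO[Si](c1ccccc1)(c1ccccc1)C(C)(C)C | intermediate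
12 | nerol, (2Z)-3,7-dimethylocta-2,6-dien-1-ol | CC(C)=CCC/C(C)=C\CO | starting material
13 | tert-butyl{[(2Z)-3,7-dimethylocta-2,6-dien-1-yl]oxy}diphenylsilane | CC(C)=CCC/C(C)=C\CO[Si](c1ccccc1)(c1ccccc1)C(C)(C)C | intermediate
14 | (6Z)-3-bromo-8-[(tert-butyldiphenylsilyl)oxy]-2,6-dimethyloct-6-en-2-ol (racemic) | CC(C)(O)C(Br)CC/C(C)=C\CO[Si](c1ccccc1)(c1ccccc1)C(C)(C)C | intermediate
15 | tert-butyl{[(2Z)-5-(3,3-dimethyloxiran-2-yl)-3-methylpent-2-en-1-yl]oxy}diphenylsilane (racemic) | CC1(C)OC1CC/C(C)=C\CO[Si](c1ccccc1)(c1ccccc1)C(C)(C)C | intermediate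
16 | (4Z)-6-[(tert-butyldiphenylsilyl)oxy]-4-methylhex-4-enal | O=CCC/C(C)=C\CO[Si](c1ccccc1)(c1ccccc1)C(C)(C)C | intermediate
17 | lithium dienolate of 11 (lithium 2-alkyl-6-methylcyclohexa-1,5-dien-1-olate) | C/C(=C/CCC1=CCCC(C)=C1O[Li])CO[Si](c1ccccc1)(c1ccccc1)C(C)(C)C | intermediate
18 | trans-4,5-diphenyl-1,3-ditosyl-1,3,2-diazaborolidin-2-yl dienolate of 11 (one enantiomer; controller drawn without its configuration) | C/C(=C/CCC1=CCCC(C)=C1OB1N(S(=O)(=O)c2ccc(C)cc2)C(c2ccccc2)C(c2ccccc2)N1S(=O)(=O)c1ccc(C)cc1)CO[Si](c1ccccc1)(c1ccccc1)C(C)(C)C | intermediate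
19 | (6R)-6-{(1R,4Z)-6-[(tert-butyldiphenylsilyl)oxy]-1-hydroxy-4-methylhex-4-en-1-yl}-2-{(3Z)-5-[(tert-butyldiphenylsilyl)oxy]-4-methylpent-3-en-1-yl}-6-methylcyclohex-2-en-1-one | C/C(=C/CCC1=CCC[C@](C)([C@H](O)CC/C(C)=C\CO[Si](c2ccccc2)(c2ccccc2)C(C)(C)C)C1=O)CO[Si](c1ccccc1)(c1ccccc1)C(C)(C)C | intermediate
20 | triethylsilyl ether of 19 | C/C(=C/CCC1=CCC[C@](C)([C@H](O[Si](CC)(CC)CC)CC/C(C)=C\CO[Si](c2ccccc2)(c2ccccc2)C(C)(C)C)C1=O)CO[Si](c1ccccc1)(c1ccccc1)C(C)(C)C | intermediate
21 | (7R)-3-{(3Z)-5-[(tert-butyldiphenylsilyl)oxy]-4-methylpent-3-en-1-yl}-7-{(1R,4Z)-6-[(tert-butyldiphenylsilyl)oxy]-4-methyl-1-[(triethylsilyl)oxy]hex-4-en-1-yl}-7-methyl-6,7-dihydrooxepin-2(5H)-one | C/C(=C/CCC1=CCC[C@](C)([C@H](O[Si](CC)(CC)CC)CC/C(C)=C\CO[Si](c2ccccc2)(c2ccccc2)C(C)(C)C)OC1=O)CO[Si](c1ccccc1)(c1ccccc1)C(C)(C)C | intermediate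
22 | (7R)-7-[(1R,4Z)-1,6-dihydroxy-4-methylhex-4-en-1-yl]-3-[(3Z)-5-hydroxy-4-methylpent-3-en-1-yl]-7-methyl-6,7-dihydrooxepin-2(5H)-one | C/C(=C/CCC1=CCC[C@](C)([C@H](O)CC/C(C)=C\CO)OC1=O)CO | target

## Step count and risks

Total step count: 12. Longest linear sequence: 9 steps (steps 1–5, then 9–12).

The three steps most likely to fail:

**Step 11 (oxygen insertion).** The hindered, conjugated carbonyl may add the silyl peroxide too slowly, so that Lewis-acid-induced retro-aldol cleavage or desilylation overtakes the rearrangement. The β-silyloxy group also lowers the migratory aptitude of the quaternary carbon, which could let the alkenyl carbon migrate instead. The fallback sets out from 20 and uses the olefins' own epoxides as protecting groups. Excess m-CPBA with NaHCO3 in CH2Cl2 should carry out the peracid Baeyer–Villiger oxidation (known regiochemistry for 6,6-disubstituted cyclohex-2-enones) and at the same time epoxidise both trisubstituted side-chain olefins, giving the bis-epoxy lactone F1 as a mixture of epoxide diastereomers. Rhodium(II) acetate-catalysed deoxygenation with dimethyl diazomalonate in refluxing toluene, which is stereospecific with retention of olefin geometry, should then return both (Z)-olefins. The fallback comes back to the route at 21.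

**Step 9 (key aldol).** The crowded tetrasubstituted enolborinate may discriminate the aldehyde faces poorly or add sluggishly, and the aldolate may revert by retro-aldol cleavage. The fallback replaces reagent control by substrate control from a temporary stereocentre. It sets out from 16: enantioselective organocatalytic α-chlorination (N-chlorosuccinimide, a C2-symmetric 2,5-diphenylpyrrolidine catalyst of the hand that gives the R chloride, CH2Cl2) should give the (2R)-2-chloro aldehyde F2. The lithium dienolate 17 of enone 11 (LDA, THF, −78 °C) should add to F2 under 1,2-induction by the antiperiplanar C–Cl dipole, with the same chair arrangement, to give the 1,2-anti chlorohydrin F3. Radical dechlorination (Bu3SnH at high concentration, AIBN, toluene, 80 °C) then removes the auxiliary chlorine. The fallback comes back to the route at 19.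

**Step 5 (Birch reductive alkylation).** The methoxy group may be lost reductively or the ring over-reduced in the dissolving-metal step, and residual metal may transfer electrons to the iodide instead of allowing alkylation. The fallback builds the same enone by cross-coupling and sets out from 7. Iodine–lithium exchange (t-BuLi, Et2O, −78 °C) and trapping with 9-methoxy-9-borabicyclo[3.3.1]nonane should give the lithium alkyl(methoxy)borinate F4. Commercial 6-methylcyclohex-2-en-1-one is α-iodinated (I2, pyridine, CH2Cl2) to 2-iodo-6-methylcyclohex-2-en-1-one F5. B-alkyl Suzuki–Miyaura coupling of F4 with F5 (PdCl2(dppf), AsPh3, Cs2CO3, DMF/THF/H2O, rt) should join the two. The fallback comes back to the route at 11.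

## Further compounds

F1 | step 11 | (7R)-7-methyl-6,7-dihydrooxepin-2(5H)-one 21 with both side-chain olefins as cis-epoxides (mixture of epoxide diastereomers) | CC1(CO[Si](c2ccccc2)(c2ccccc2)C(C)(C)C)OC1CCC1=CCC[C@](C)([C@H](O[Si](CC)(CC)CC)CCC2(C)OC2CO[Si](c2ccccc2)(c2ccccc2)C(C)(C)C)OC1=O
F2 | step 9 | (2R,4Z)-6-[(tert-butyldiphenylsilyl)oxy]-2-chloro-4-methylhex-4-enal | O=C[C@H](Cl)C/C(C)=C\CO[Si](c1ccccc1)(c1ccccc1)C(C)(C)C
F3 | step 9 | (6R)-6-{(1S,2R,4Z)-6-[(tert-butyldiphenylsilyl)oxy]-2-chloro-1-hydroxy-4-methylhex-4-en-1-yl}-2-{(3Z)-5-[(tert-butyldiphenylsilyl)oxy]-4-methylpent-3-en-1-yl}-6-methylcyclohex-2-en-1-one | C/C(=C/CCC1=CCC[C@](C)([C@H](O)[C@H](Cl)C/C(C)=C\CO[Si](c2ccccc2)(c2ccccc2)C(C)(C)C)C1=O)CO[Si](c1ccccc1)(c1ccccc1)C(C)(C)C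
F4 | step 5 | lithium {(3Z)-5-[(tert-butyldiphenylsilyl)oxy]-4-methylpent-3-en-1-yl}(methoxy)-9-borabicyclo[3.3.1]nonan-9-uide | [Li+].CO[B-]1(CC/C=C(/C)CO[Si](c2ccccc2)(c2ccccc2)C(C)(C)C)C2CCCC1CCC2
F5 | step 5 | 2-iodo-6-methylcyclohex-2-en-1-one (racemic) | CC1CCC=C(I)C1=O
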